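**Plan**
- Retrosynthetic cuts: the bond from chromanone C2 to C5 of the dihydrobenzofuran, then O1–C2 of the dihydrofuran, then C2–C3 of the dihydrofuran (an enolate benzylation).
- Enabling feature: in the dihydrofuran ring, C2 is the benzylic carbon para to the guaiacyl OH, and O1 is a phenol oxygen on the neighbouring arene, ortho to the carbon that carries C3. A para-quinone methide at C2 can therefore be closed by O1.
- Forward order: 2,3-dihydroxybenzaldehyde becomes an arylacetyl oxazolidinone, which is benzylated with a vanillyl bromide (C2–C3). Reduction and phenol unmasking follow, then DDQ closes the dihydrofuran. Borylation and Rh-catalysed 1,4-addition to a preformed 5,7-bis(benzyloxy)chromone attach the chromanone, and hydrogenolysis finishes.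
- Stereochemistry: C3 comes from the Evans alkylation with (S)-4-benzyloxazolidinone, C2 is relayed trans from C3 in the cyclisation, and the chromanone C2 is set by the chiral rhodium catalyst.

Key step: step 13

Assumption: the (S)-configured biaryl bisphosphine is taken to give the (2S)-chromanone, by analogy with the facial sense of Rh/biaryl-bisphosphine additions to cyclic enones; if a trial addition shows the opposite sense, the ligand antipode is used.

**Step 1**
Reactants: 1 2,3-dihydroxybenzaldehyde
Product: 2 3-(benzyloxy)-2-hydroxybenzaldehyde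
Conditions: NaH (2.2 equiv), DMSO, rt; then BnBr (1.0 equiv), rt; aq HCl work-up
Reagents that add atoms: benzyl bromide, BrCc1ccccc1
Why: Williamson etherification of the dianion, in which the O3 phenoxide is not tied to the formyl group and is the more nucleophilic site, so one equivalent of benzyl bromide should alkylate O3 only.

**Step 2**
Reactants: 2 3-(benzyloxy)-2-hydroxybenzaldehyde
Product: 3 3-(benzyloxy)-5-bromo-2-hydroxybenzaldehyde
Conditions: Br2 (1.05 equiv), NaOAc, AcOH, rt
Reagents that add atoms: bromine, BrBr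
Why: Electrophilic aromatic bromination directed para to the free phenol (C5), as in the bromination of o-vanillin; the benzyl ring is not activated.

**Step 3**
Reactants: 3 3-(benzyloxy)-5-bromo-2-hydroxybenzaldehyde
Product: 4 2-(allyloxy)-3-(benzyloxy)-5-bromobenzaldehyde
Conditions: allyl bromide, K2CO3, DMF, 50 °C
Reagents that add atoms: allyl bromide, C=CCBr
Why: Williamson ether synthesis on the remaining phenol, giving a phenol mask that can later be removed without touching the benzyl ether or the aryl bromide.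

**Step 4**
Reactants: 4 2-(allyloxy)-3-(benzyloxy)-5-bromobenzaldehyde
Product: 6 [2-(allyloxy)-3-(benzyloxy)-5-bromophenyl]acetonitrile, via N-(1-tosylvinyl)formamide 5 (not isolated)
Conditions: TosMIC, t-BuOK, DME, −40 °C; then MeOH, reflux
Reagents that add atoms: tosylmethyl isocyanide (TosMIC), Cc1ccc(S(=O)(=O)C[N+]#[C-])cc1
Why: van Leusen reductive cyanation of an aromatic aldehyde, in which the TosMIC anion adds to the formyl group, the adduct rearranges under excess base to formamide 5, and methanolysis removes the formyl group and expels sulfinate to leave the homologous nitrile.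

**Step 5**
Reactants: 6 [2-(allyloxy)-3-(benzyloxy)-5-bromophenyl]acetonitrile
Product: 7 [2-(allyloxy)-3-(benzyloxy)-5-bromophenyl]acetic acid
Conditions: KOH, EtOH/H2O, reflux; then aq HCl
Reagents that add atoms: potassium hydroxide, [K+].[OH-]; water, O
Why: Alkaline nitrile hydrolysis, to which the aryl bromide and the allyl and benzyl ethers are inert.

**Step 6**
Reactants: 7 [2-(allyloxy)-3-(benzyloxy)-5-bromophenyl]acetic acid
Product: 9 (4S)-3-{[2-(allyloxy)-3-(benzyloxy)-5-bromophenyl]acetyl}-4-benzyl-1,3-oxazolidin-2-one, via mixed pivalic anhydride 8 (not isolated)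
Conditions: PivCl, Et3N, THF, −20 °C; then (S)-4-benzyl-1,3-oxazolidin-2-one, LiCl, −20 °C to rt
Reagents that add atoms: (S)-4-benzyl-1,3-oxazolidin-2-one, O=C1N[C@@H](Cc2ccccc2)CO1; pivaloyl chloride, CC(C)(C)C(Cl)=O (its atoms stay only in 8)
Why: Mixed-anhydride N-acylation of the oxazolidinone (LiCl/Et3N variant), in which the hindered pivaloyl carbonyl directs attack to the arylacetyl carbonyl.

**Step 7**
Reactants: 10 vanillin
Product: 11 4-(allyloxy)-3-methoxybenzaldehyde
Conditions: allyl bromide, K2CO3, DMF, rt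
Reagents that add atoms: allyl bromide, C=CCBr
Why: Williamson ether synthesis, giving the guaiacyl phenol the same mask as the other phenol so that both can be released together.

**Step 8**
Reactants: 11 4-(allyloxy)-3-methoxybenzaldehyde
Product: 12 [4-(allyloxy)-3-methoxyphenyl]methanol
Conditions: NaBH4, MeOH, 0 °C
Reagents that add atoms: none
Why: Borohydride reduction of an aryl aldehyde to the benzylic alcohol.

**Step 9**
Reactants: 12 [4-(allyloxy)-3-methoxyphenyl]methanol
Product: 13 4-(allyloxy)-3-methoxybenzyl bromide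
Conditions: PBr3 (0.4 equiv), Et2O, 0 °C; used at once
Reagents that add atoms: phosphorus tribromide, BrP(Br)Br
Why: Conversion of a benzylic alcohol to the bromide through its bromophosphite ester; the electron-rich bromide is not stored.

**Step 10**
Reactants: 9 (4S)-3-{[2-(allyloxy)-3-(benzyloxy)-5-bromophenyl]acetyl}-4-benzyl-1,3-oxazolidin-2-one; 13 4-(allyloxy)-3-methoxybenzyl bromide
Product: 14 (4S)-3-{(2S)-2-[2-(allyloxy)-3-(benzyloxy)-5-bromophenyl]-3-[4-(allyloxy)-3-methoxyphenyl]propanoyl}-4-benzyl-1,3-oxazolidin-2-one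
Conditions: NaHMDS (1.05 equiv), THF, −78 °C; then 13, −78 to −40 °C; AcOH quench at −78 °C
Reagents that add atoms: none
Why: Evans asymmetric alkylation, in which the chelated Z-sodium enolate of the arylacetyl imide is benzylated on the face opposite the auxiliary benzyl group, which with the (S)-auxiliary should give the 2S centre (the later C3); a cold acidic quench guards the acidic α-aryl centre against epimerisation.

**Step 11**
Reactants: 14 the alkylated imide
Product: 15 (2S)-2-[2-(allyloxy)-3-(benzyloxy)-5-bromophenyl]-3-[4-(allyloxy)-3-methoxyphenyl]propan-1-ol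
Conditions: LiBH4, MeOH (1 equiv), THF, 0 °C
Reagents that add atoms: none
Why: Reductive cleavage of the N-acyl oxazolidinone with lithium borohydride, which releases the primary alcohol and the auxiliary without enolising the α-aryl centre.

**Step 12**
Reactants: 15 (2S)-2-[2-(allyloxy)-3-(benzyloxy)-5-bromophenyl]-3-[4-(allyloxy)-3-methoxyphenyl]propan-1-ol
Product: 16 2-(benzyloxy)-4-bromo-6-[(2S)-1-hydroxy-3-(4-hydroxy-3-methoxyphenyl)propan-2-yl]phenol
Conditions: Pd(PPh3)4 (5 mol %), morpholine, THF, rt
Reagents that add atoms: none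
Why: Tsuji–Trost deallylation of both aryl allyl ethers with morpholine as allyl acceptor; at room temperature the electron-rich aryl bromide should not undergo oxidative addition, and the benzyl ether is untouched.

**Step 13**
Reactants: 16 2-(benzyloxy)-4-bromo-6-[(2S)-1-hydroxy-3-(4-hydroxy-3-methoxyphenyl)propan-2-yl]phenol
Product: 18 4-[(2R,3S)-7-(benzyloxy)-5-bromo-3-(hydroxymethyl)-2,3-dihydro-1-benzofuran-2-yl]-2-methoxyphenol, via para-quinone methide 17 (not isolated)
Conditions: DDQ (1.0 equiv, added in portions), 4 Å MS, CH2Cl2/1,4-dioxane 4:1, 0 °C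
Reagents that add atoms: none
Why: DDQ removes hydride from the CH2 para to the guaiacyl OH of 16 (charge-transfer complex, then loss of the phenol proton) to give para-quinone methide 17, and the phenol oxygen of the neighbouring arene adds to its exocyclic carbon, the future C2, while the guaiacol rearomatises. The closest known reaction type is the DDQ dehydrogenative cyclisation of 2'-hydroxyisoflavans to pterocarpans and of 1-(2-hydroxyaryl)-3-(4-oxyaryl)propanes to flavans, together with the phenol trapping of lignin quinone methides. The dihydrofuran ring (O1–C2–C3–C3a–C7a) closes by 5-exo-trig conjugate addition, the C2=C bond to the quinoid ring lying outside the new ring. C2 is the one new stereocentre and is controlled by C3: in the closing transition state the quinoid ring avoids the hydroxymethyl group, and because the O1–C2 bond of a free-phenolic phenylcoumaran can reopen to 17 in the weakly acidic medium (DDQH2), any cis isomer should drain to the more stable trans (2R,3S) ring. The step needs selectivity between the two phenols, between substrate and product, and between ring closure and tautomerisation of 17 to a stilbene that would erase C3: the bromine makes the other phenol ring the poorer donor and its only benzylic hydrogen (C3–H) is tertiary and held near the arene plane by allylic strain, DDQ is limited to one equivalent at 0 °C so that the C2–H of the product is not dehydrogenated to the benzofuran, and no base is present, so the adjacent phenol should win. The free hydroxymethyl group is a spectator, since it could reach C2 only through an oxetane.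

**Step 14**
Reactants: 18 4-[(2R,3S)-7-(benzyloxy)-5-bromo-3-(hydroxymethyl)-2,3-dihydro-1-benzofuran-2-yl]-2-methoxyphenol
Product: 19 {(2R,3S)-7-(benzyloxy)-2-[4-(benzyloxy)-3-methoxyphenyl]-5-bromo-2,3-dihydro-1-benzofuran-3-yl}methanol
Conditions: BnBr (1.1 equiv), K2CO3, DMF, rt
Reagents that add atoms: benzyl bromide, BrCc1ccccc1
Why: Williamson etherification selective for the phenol over the primary alcohol under carbonate; capping the phenol also blocks reopening of the dihydrofuran to the quinone methide in the later basic and warm steps.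

**Step 15**
Reactants: 19 {(2R,3S)-7-(benzyloxy)-2-[4-(benzyloxy)-3-methoxyphenyl]-5-bromo-2,3-dihydro-1-benzofuran-3-yl}methanol
Product: 20 {(2R,3S)-7-(benzyloxy)-2-[4-(benzyloxy)-3-methoxyphenyl]-3-(hydroxymethyl)-2,3-dihydro-1-benzofuran-5-yl}boronic acid
Conditions: B2(OH)4 (2 equiv), XPhos Pd G2 (2 mol %), XPhos (4 mol %), KOAc, EtOH, 80 °C; crude acid used directly
Reagents that add atoms: tetrahydroxydiboron, OB(O)B(O)O
Why: Palladium-catalysed Miyaura-type borylation of an aryl bromide with tetrahydroxydiboron, which gives the boronic acid directly and tolerates the free alcohol and the benzyl ethers.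

**Step 16**
Reactants: 21 2',4',6'-trihydroxyacetophenone
Product: 22 1-[2,4-bis(benzyloxy)-6-hydroxyphenyl]ethan-1-one
Conditions: BnBr (2.1 equiv), K2CO3, DMF, rt
Reagents that add atoms: benzyl bromide, BrCc1ccccc1
Why: Williamson etherification in which one ortho hydroxyl stays free because its hydrogen bond to the ketone lowers its nucleophilicity.

**Step 17**
Reactants: 22 1-[2,4-bis(benzyloxy)-6-hydroxyphenyl]ethan-1-one
Product: 24 5,7-bis(benzyloxy)-4H-chromen-4-one, via enaminone 23 (not isolated)
Conditions: DMF-DMA, toluene, 100 °C; then conc HCl, CH2Cl2, 40 °C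
Reagents that add atoms: N,N-dimethylformamide dimethyl acetal, COC(OC)N(C)C
Why: Enaminone chromone synthesis, in which condensation of the methyl ketone with the formamide acetal is followed by acid-promoted addition of the ortho phenol and loss of dimethylamine.

**Step 18**
Reactants: 20 the boronic acid; 24 5,7-bis(benzyloxy)-4H-chromen-4-one
Product: 25 (2S)-5,7-bis(benzyloxy)-2-{(2R,3S)-7-(benzyloxy)-2-[4-(benzyloxy)-3-methoxyphenyl]-3-(hydroxymethyl)-2,3-dihydro-1-benzofuran-5-yl}-2,3-dihydro-4H-chromen-4-one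
Conditions: [Rh(OH)(cod)]2 (2.5 mol %), (S)-MeO-F12-BIPHEP [(S)-2,2'-bis[bis(3,4,5-trifluorophenyl)phosphino]-6,6'-dimethoxybiphenyl] (5.5 mol %), 24 (2 equiv), toluene/H2O, 40 °C
Reagents that add atoms: none
Why: Hayashi–Miyaura rhodium-catalysed asymmetric 1,4-addition of an arylboronic acid to a chromone, in which the aryl–rhodium species adds to C2 of 24 and water protonates the rhodium enolate; the electron-poor bisphosphine speeds insertion and suppresses a second 1,2-addition, the ligand rather than the remote C2/C3 centres should fix the new 2S centre, and the cheap chromone is used in excess.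

**Step 19**
Reactants: 25 the tetrabenzyl flavanone
Product: 26 silyhermin B
Conditions: H2 (1 atm), 10% Pd/C, EtOAc/MeOH, rt; stopped when the last ether is gone
Reagents that add atoms: none
Why: Heterogeneous hydrogenolysis of the four aryl benzyl ethers, which are cleaved much faster than the two cyclic benzylic C–O bonds at 1 atm and room temperature, under neutral conditions that leave the base-labile flavanone centre untouched.

**Compound list**
1 | 2,3-dihydroxybenzaldehyde | O=Cc1cccc(O)c1O | starting material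
2 | 3-(benzyloxy)-2-hydroxybenzaldehyde | O=Cc1cccc(OCc2ccccc2)c1O | intermediate
3 | 3-(benzyloxy)-5-bromo-2-hydroxybenzaldehyde | O=Cc1cc(Br)cc(OCc2ccccc2)c1O | intermediate
4 | 2-(allyloxy)-3-(benzyloxy)-5-bromobenzaldehyde | O=Cc1cc(Br)cc(OCc2ccccc2)c1OCC=C | intermediate
5 | N-{2-[2-(allyloxy)-3-(benzyloxy)-5-bromophenyl]-1-tosylethenyl}formamide (not isolated) | O=CNC(=Cc1cc(Br)cc(OCc2ccccc2)c1OCC=C)S(=O)(=O)c1ccc(C)cc1 | intermediate
6 | [2-(allyloxy)-3-(benzyloxy)-5-bromophenyl]acetonitrile | N#CCc1cc(Br)cc(OCc2ccccc2)c1OCC=C | intermediate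
7 | [2-(allyloxy)-3-(benzyloxy)-5-bromophenyl]acetic acid | OC(=O)Cc1cc(Br)cc(OCc2ccccc2)c1OCC=C | intermediate
8 | [2-(allyloxy)-3-(benzyloxy)-5-bromophenyl]acetic pivalic anhydride (not isolated) | CC(C)(C)C(=O)OC(=O)Cc1cc(Br)cc(OCc2ccccc2)c1OCC=C | intermediate
9 | (4S)-3-{[2-(allyloxy)-3-(benzyloxy)-5-bromophenyl]acetyl}-4-benzyl-1,3-oxazolidin-2-one | O=C(Cc1cc(Br)cc(OCc2ccccc2)c1OCC=C)N1C(=O)OC[C@@H]1Cc1ccccc1 | intermediate
10 | vanillin | COc1cc(C=O)ccc1O | starting material
11 | 4-(allyloxy)-3-methoxybenzaldehyde | COc1cc(C=O)ccc1OCC=C | intermediate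
12 | [4-(allyloxy)-3-methoxyphenyl]methanol | COc1cc(CO)ccc1OCC=C | intermediate
13 | 4-(allyloxy)-3-methoxybenzyl bromide | COc1cc(CBr)ccc1OCC=C | intermediate
14 | (4S)-3-{(2S)-2-[2-(allyloxy)-3-(benzyloxy)-5-bromophenyl]-3-[4-(allyloxy)-3-methoxyphenyl]propanoyl}-4-benzyl-1,3-oxazolidin-2-one | O=C([C@@H](Cc1ccc(OCC=C)c(OC)c1)c1cc(Br)cc(OCc2ccccc2)c1OCC=C)N1C(=O)OC[C@@H]1Cc1ccccc1 | intermediate
15 | (2S)-2-[2-(allyloxy)-3-(benzyloxy)-5-bromophenyl]-3-[4-(allyloxy)-3-methoxyphenyl]propan-1-ol | OC[C@@H](Cc1ccc(OCC=C)c(OC)c1)c1cc(Br)cc(OCc2ccccc2)c1OCC=C | intermediate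
16 | 2-(benzyloxy)-4-bromo-6-[(2S)-1-hydroxy-3-(4-hydroxy-3-methoxyphenyl)propan-2-yl]phenol | OC[C@@H](Cc1ccc(O)c(OC)c1)c1cc(Br)cc(OCc2ccccc2)c1O | intermediate
17 | 4-{(2S)-2-[3-(benzyloxy)-5-bromo-2-hydroxyphenyl]-3-hydroxypropylidene}-2-methoxycyclohexa-2,5-dien-1-one (not isolated) | COC1=CC(=C[C@H](CO)c2cc(Br)cc(OCc3ccccc3)c2O)C=CC1=O | intermediate
18 | 4-[(2R,3S)-7-(benzyloxy)-5-bromo-3-(hydroxymethyl)-2,3-dihydro-1-benzofuran-2-yl]-2-methoxyphenol (trans) | COc1cc([C@@H]2Oc3c(OCc4ccccc4)cc(Br)cc3[C@H]2CO)ccc1O | intermediate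
19 | {(2R,3S)-7-(benzyloxy)-2-[4-(benzyloxy)-3-methoxyphenyl]-5-bromo-2,3-dihydro-1-benzofuran-3-yl}methanol | COc1cc([C@@H]2Oc3c(OCc4ccccc4)cc(Br)cc3[C@H]2CO)ccc1OCc1ccccc1 | intermediate
20 | {(2R,3S)-7-(benzyloxy)-2-[4-(benzyloxy)-3-methoxyphenyl]-3-(hydroxymethyl)-2,3-dihydro-1-benzofuran-5-yl}boronic acid | COc1cc([C@@H]2Oc3c(OCc4ccccc4)cc(B(O)O)cc3[C@H]2CO)ccc1OCc1ccccc1 | intermediate
21 | 2',4',6'-trihydroxyacetophenone | CC(=O)c1c(O)cc(O)cc1O | starting material
22 | 1-[2,4-bis(benzyloxy)-6-hydroxyphenyl]ethan-1-one | CC(=O)c1c(O)cc(OCc2ccccc2)cc1OCc1ccccc1 | intermediate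
23 | (E)-1-[2,4-bis(benzyloxy)-6-hydroxyphenyl]-3-(dimethylamino)prop-2-en-1-one (not isolated) | CN(C)/C=C/C(=O)c1c(O)cc(OCc2ccccc2)cc1OCc1ccccc1 | intermediate
24 | 5,7-bis(benzyloxy)-4H-chromen-4-one | O=c1ccoc2cc(OCc3ccccc3)cc(OCc3ccccc3)c12 | intermediate
25 | (2S)-5,7-bis(benzyloxy)-2-{(2R,3S)-7-(benzyloxy)-2-[4-(benzyloxy)-3-methoxyphenyl]-3-(hydroxymethyl)-2,3-dihydro-1-benzofuran-5-yl}-2,3-dihydro-4H-chromen-4-one | COc1cc([C@@H]2Oc3c(OCc4ccccc4)cc([C@@H]4CC(=O)c5c(OCc6ccccc6)cc(OCc6ccccc6)cc5O4)cc3[C@H]2CO)ccc1OCc1ccccc1 | intermediate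
26 | silyhermin B | COc1cc([C@@H]2Oc3c(O)cc([C@@H]4CC(=O)c5c(O)cc(O)cc5O4)cc3[C@H]2CO)ccc1O | target

**Step count**
Total: 19 steps. Longest linear sequence: 14 steps (steps 1–6, 10–15, 18, 19).

**Steps most likely to fail**

Step 13. The oxidant may go on to dehydrogenate the C2–H of the product to the benzofuran, may attack the other phenol, or the quinone methide may tautomerise to a stilbene before it is closed. The fallback reaches the same quinone methide by dehydration instead of dehydrogenation. It sets out from acid 7. Its mixed anhydride 8 acylates (R)-4-benzyl-1,3-oxazolidin-2-one to give the enantiomeric-auxiliary imide F1. The (R)-auxiliary is needed because the boron aldol uses the enolate face opposite to that of the chelated alkylation. An Evans syn-aldol reaction (Bu2BOTf, i-Pr2NEt, CH2Cl2, −78 to 0 °C) with aldehyde 11 should give the syn-aldol imide F2. LiBH4 reduction gives the 1,3-diol F3, and Pd(PPh3)4/morpholine removes both allyl groups to give the bis-phenol diol F4. A catalytic acid (Amberlyst 15, CH2Cl2, rt) then ionises the para-hydroxybenzylic alcohol to quinone methide 17, which closes as in the main route. The fallback rejoins the route at 18.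

Step 18. Protodeboronation of the limiting boronic acid may outrun insertion of the electron-rich, 5-substituted chromone, or facial control may be poor. The fallback builds the chromanone by the chalcone route and sets out from bromide 19. Bromine–lithium exchange (n-BuLi, 2.2 equiv, THF, −78 °C, the first equivalent forming the alkoxide) and DMF give the 5-carbaldehyde F5. Claisen–Schmidt condensation with acetophenone 22 (KOH, EtOH, rt) gives the 2'-hydroxychalcone F6. Oxa-Michael ring closure (NaOAc, EtOH, reflux) would give the flavanone as both C2 epimers, 25 and the (2R)-epimer F7, to be separated by preparative HPLC. The fallback rejoins the route at 25.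

Step 4. The cyclic TosMIC adduct may lose sulfinate before it ring-opens, which leads to an oxazole, or the hindered ortho-alkoxy aldehyde may add slowly. The fallback sets out from aldehyde 4. A Wittig reaction with (methoxymethyl)triphenylphosphonium chloride and t-BuOK in THF gives the enol ether F8. Mild acid hydrolysis (aq HCl, THF) gives the arylacetaldehyde F9. Pinnick oxidation (NaClO2, NaH2PO4, 2-methyl-2-butene, t-BuOH/H2O) gives the acid. The fallback rejoins the route at 7.

**Further compounds**
F1 | step 13 | (4R)-3-{[2-(allyloxy)-3-(benzyloxy)-5-bromophenyl]acetyl}-4-benzyl-1,3-oxazolidin-2-one | O=C(Cc1cc(Br)cc(OCc2ccccc2)c1OCC=C)N1C(=O)OC[C@H]1Cc1ccccc1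
F2 | step 13 | (4R)-3-{(2R,3R)-2-[2-(allyloxy)-3-(benzyloxy)-5-bromophenyl]-3-[4-(allyloxy)-3-methoxyphenyl]-3-hydroxypropanoyl}-4-benzyl-1,3-oxazolidin-2-one | O=C([C@@H]([C@@H](O)c1ccc(OCC=C)c(OC)c1)c1cc(Br)cc(OCc2ccccc2)c1OCC=C)N1C(=O)OC[C@H]1Cc1ccccc1
F3 | step 13 | (1R,2S)-2-[2-(allyloxy)-3-(benzyloxy)-5-bromophenyl]-1-[4-(allyloxy)-3-methoxyphenyl]propane-1,3-diol | OC[C@@H]([C@@H](O)c1ccc(OCC=C)c(OC)c1)c1cc(Br)cc(OCc2ccccc2)c1OCC=C
F4 | step 13 | (1R,2S)-2-[3-(benzyloxy)-5-bromo-2-hydroxyphenyl]-1-(4-hydroxy-3-methoxyphenyl)propane-1,3-diol | OC[C@@H]([C@@H](O)c1ccc(O)c(OC)c1)c1cc(Br)cc(OCc2ccccc2)c1O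
F5 | step 18 | (2R,3S)-7-(benzyloxy)-2-[4-(benzyloxy)-3-methoxyphenyl]-3-(hydroxymethyl)-2,3-dihydro-1-benzofuran-5-carbaldehyde | COc1cc([C@@H]2Oc3c(OCc4ccccc4)cc(C=O)cc3[C@H]2CO)ccc1OCc1ccccc1
F6 | step 18 | (E)-1-[2,4-bis(benzyloxy)-6-hydroxyphenyl]-3-{(2R,3S)-7-(benzyloxy)-2-[4-(benzyloxy)-3-methoxyphenyl]-3-(hydroxymethyl)-2,3-dihydro-1-benzofuran-5-yl}prop-2-en-1-one | COc1cc([C@@H]2Oc3c(OCc4ccccc4)cc(/C=C/C(=O)c4c(O)cc(OCc5ccccc5)cc4OCc4ccccc4)cc3[C@H]2CO)ccc1OCc1ccccc1
F7 | step 18 | (2R)-5,7-bis(benzyloxy)-2-{(2R,3S)-7-(benzyloxy)-2-[4-(benzyloxy)-3-methoxyphenyl]-3-(hydroxymethyl)-2,3-dihydro-1-benzofuran-5-yl}-2,3-dihydro-4H-chromen-4-one | COc1cc([C@@H]2Oc3c(OCc4ccccc4)cc([C@H]4CC(=O)c5c(OCc6ccccc6)cc(OCc6ccccc6)cc5O4)cc3[C@H]2CO)ccc1OCc1ccccc1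
F8 | step 4 | 1-(allyloxy)-2-(benzyloxy)-4-bromo-6-(2-methoxyethenyl)benzene (E/Z mixture) | COC=Cc1cc(Br)cc(OCc2ccccc2)c1OCC=C
F9 | step 4 | [2-(allyloxy)-3-(benzyloxy)-5-bromophenyl]acetaldehyde | O=CCc1cc(Br)cc(OCc2ccccc2)c1OCC=C
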